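## The problem

Larreantin is a 2-methoxy-1,4-naphthoquinone. Ring A is the quinone ring (C1=O, C2–OMe, C3–H, C4=O, C4a, C8a). Ring B is the benzenoid ring, with four different neighbours in a row: C5–H, C6–CH2Ar (4-hydroxy-3-methoxybenzyl), C7–CH3 and C8–Ar (4-hydroxy-3-methoxyphenyl).

- There is no stereocentre, so the whole problem is regiochemistry. Two relations must be fixed: the order H / benzyl / methyl / aryl around ring B, and the placement of the C2 methoxy group next to the C1 carbonyl that lies peri to the C8 aryl group.
- The skeleton holds three oxygenated arenes of similar nucleophilicity (ring A at the hydroquinone-ether level and two guaiacyl rings). C6 and C8 each carry two aryl-bearing arms, so a cationic or radical-cation ring closure can choose the wrong ring.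
- The quinone is a vinylogous ester: the C2 methoxy group is lost to hydroxide, amines or strong Lewis acids. The free guaiacols are oxidized by the reagents that make quinones. The phenols must therefore stay masked through every oxidation and be freed last under neutral conditions.
- The enabling feature: C7(CH3)–C8(Ar) is an intact (E)-propenylguaiacol (isoeugenol) double bond. The rest, ring A with C5=C6–CH2Ar, is a 2-methoxy-5-alkenyl-1,4-benzoquinone whose atoms C8a=C4a–C5=C6 form an electron-poor diene. Because the C2 methoxy group makes C4=O a vinylogous ester, the diene is polarized by C1=O alone, with C6 as its electrophilic end. That is the orientation the target needs.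

## Retrosynthesis

**12 ⇒ 10 (phenol O–H bonds).** Only the two guaiacol O–H bonds are cut. Benzyl ethers are chosen because they keep the dienophile electron-rich and survive tetravalent cerium, MnO2 and DDQ. Hydrogenolysis is neutral; it reduces the quinone to hydroquinone 11, which air returns to the quinone. Acetates would deactivate the dienophile.

**10 ⇒ 9 (oxidation level of ring B).** Two hydrogens are added back at C7 and C8. The 7,8-dihydronaphthoquinone 9 is what a cycloaddition delivers. The forward step is a dehydrogenation that erases both stereocentres, so no selectivity is asked of it.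

**9 ⇒ 8 ⇒ 7 ⇒ 5 + 6 (key cut: C6–C7 and C8–C8a).** Ring B is opened into vinylquinone 5 (diene C8a=C4a–C5=C6) and O-benzylisoeugenol 6 (dienophile C7=C8).
- Against the neighbouring cut C4a–C5 / C8–C8a (quinone as dienophile): that cut loads all three ring-B substituents onto an acyclic diene of defined geometry.
- Against cuts through ring A: those need a contiguously tetrasubstituted benzene.
- Here one partner is purchasable and the other is a quinone with a single side chain.
- Asked of the forward reaction: head-to-tail orientation, tautomerization of cycloadduct 7 to hydroquinone 8, and oxidation to 9.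

**5 ⇒ 4 (two C=O from two C–OMe).** The quinone comes from the 2,4,5-trimethoxyphenyl ring of 4 by oxidative demethylation of the para pair C2'/C5'. The C4' methoxy group stays and becomes the C2 methoxy group of the target. The methoxy regiochemistry is thus bought with the starting material.

**4 ⇒ 2 + 3 (C5=C6 alkene).** The 1,3-diarylpropene is cut at its double bond into O-benzyleugenol 2 and α-asarone 3, joined by cross-metathesis with loss of propene. The forward step must give the E alkene, which the diene needs to reach its s-cis form.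

**2 ⇒ 1 (O–benzyl bond).** Benzylation of eugenol 1.

## Roads not taken

**Alternative 1:** cut C4a–C5 and C8–C8a. This is the obvious normal-demand Diels–Alder reaction of 2-methoxy-1,4-benzoquinone A2 with the diene A1, giving adduct A3, then two oxidations to 10.
- A1 is a 1,2,3-trisubstituted acyclic diene with a defined E geometry. No abundant building block maps onto it, and it would take four to five steps.
- Its regiocontrol rests on the modest directing effect of the 1-aryl group, perturbed by the 2-methyl and 3-benzyl groups.
- The chosen plan pairs a strongly polarized acceptor diene with a strongly polarized donor alkene, uses a purchasable 2π partner, and needs the same number of oxidations.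

**Alternative 2:** cut C1–C8a and C4–C4a (Moore ring expansion). The aryllithium from bromide A4 adds to the semisquarate A5 to give cyclobutenone A6. Thermal ring opening to a ketene and 6π closure, then oxidation, deliver 10.
- The methoxy placement is secure.
- But A4 is an unsymmetrical 1,2,3,4-tetrasubstituted benzene with no directing group. Its synthesis is the whole problem, at six or more steps, and the cascade then builds only the easy ring.

**Alternative 3:** cut the same bonds C6–C7 and C8–C8a one oxidation level lower. Anodic radical-cation cross-annulation of 4 with 6 would give dihydronaphthalene A7, then naphthalene A8, then late oxidative demethylation.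
- The two styrenes have close oxidation potentials, so homodimers and cyclobutanes compete.
- The distonic radical cation can close on three arenes: ring A at C8a, the isoeugenol ring, or the benzyl ring.
- Ring A must still be oxidized at the end beside an electron-rich naphthalene.
- In the chosen plan the quinone is the only electrophile and the only ring that can be annulated.

Key step: step 4

Assumption: the C8–aryl bond, with no ortho substituent on the aryl ring, is taken as freely rotating, so no element of chirality has to be set; the dihydro intermediates are racemic.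

## Route

Step 1
Reactants: 1 eugenol (4-allyl-2-methoxyphenol)
Product: 2 O-benzyleugenol (4-allyl-1-(benzyloxy)-2-methoxybenzene)
Conditions: BnBr (1.1 equiv), K2CO3, DMF, rt
Reagents that add atoms: benzyl bromide, BrCc1ccccc1
Why: Williamson ether synthesis (SN2 of the phenoxide on benzyl bromide); K2CO3 is too weak to move the allyl double bond into conjugation.

Step 2
Reactants: 2 O-benzyleugenol (2 equiv); 3 α-asarone ((E)-1,2,4-trimethoxy-5-(prop-1-en-1-yl)benzene)
Product: 4 1-{(E)-3-[4-(benzyloxy)-3-methoxyphenyl]prop-1-en-1-yl}-2,4,5-trimethoxybenzene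
Conditions: second-generation Grubbs catalyst RuCl2(H2IMes)(PCy3)(=CHPh) (5 mol %), 1,4-benzoquinone (10 mol %), CH2Cl2, 40 °C, argon sweep
Reagents that add atoms: none
Why: Olefin cross-metathesis of an allylarene with a propenylarene, driven by loss of propene and giving the thermodynamic E alkene; the homodimer of 2 re-enters the cycle and benzoquinone suppresses double-bond migration by ruthenium hydride species.

Step 3
Reactants: 4 the trimethoxy diarylpropene
Product: 5 2-{(E)-3-[4-(benzyloxy)-3-methoxyphenyl]prop-1-en-1-yl}-5-methoxycyclohexa-2,5-diene-1,4-dione (vinylquinone)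
Conditions: (NH4)2Ce(NO3)6 (2.5 equiv), MeCN/H2O 3:1, 0 °C, short reaction time; used at once
Reagents that add atoms: water, O
Why: Oxidative demethylation of the para-dimethoxy pair (C2'/C5') through the arene radical cation and addition of water, as for 2-alkenyl-1,4-dimethoxyarenes; the 1,2,4-trioxygenated ring is oxidized well before the isolated benzyloxy-guaiacyl ring, and the remaining methoxy group ends as the vinylogous ester.

Step 4
Reactants: 5 the vinylquinone; 6 O-benzylisoeugenol ((E)-1-(benzyloxy)-2-methoxy-4-(prop-1-en-1-yl)benzene, 3 equiv)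
Product: 9 trans-8-[4-(benzyloxy)-3-methoxyphenyl]-6-[4-(benzyloxy)-3-methoxybenzyl]-2-methoxy-7-methyl-7,8-dihydronaphthalene-1,4-dione (racemic), via cycloadduct 7 (not isolated), via dihydronaphthalenediol 8 (not isolated)
Conditions: PhMe, 60 °C, dark, no acid or base; then MnO2 (10 equiv), CH2Cl2, rt
Reagents that add atoms: none
Why: Vinyl quinone Diels–Alder reaction with inverse electron demand, in which the quinone bond C8a=C4a and the exocyclic bond C5=C6 of 5 are the 4π component and the propenyl bond C7=C8 of 6 is the 2π component; the closest known reaction type is the cycloaddition of vinylquinones with electron-rich alkenes followed by oxidation with MnO2 in the same flask. Ring B is closed by this intermolecular [4+2] cycloaddition (bonds C6–C7 and C8–C8a), probably asynchronous with C6–C7 leading. The step needs head-to-tail orientation: the C2 methoxy group damps C4=O as a vinylogous ester, so the diene LUMO is governed by C1=O with its largest coefficient at C6, while the para-benzyloxy group of 6 puts the HOMO coefficient on the methyl-bearing carbon and stabilizes developing positive charge at C8 until it collapses on C8a, the α-carbon of the C1 dienolate. Cycloadduct 7 (an isoquinone methide) aromatizes ring A by two proton shifts (C8a–H to O1, C6–H to O4) to hydroquinone 8, which MnO2 oxidizes to 9. C7-methyl and C8-aryl are set trans by suprafacial addition to the E alkene, and the endo/exo-dependent centres C6 and C8a of 7 are uncontrolled, but all of these are erased by step 5, so no stereoselectivity is required. Chemoselectivity over self-dimerization and prototropic isomerization of 5 is sought through excess 6, neutral conditions and the E side chain, which lets the diene reach its s-cis form.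

Step 5
Reactants: 9 the 7,8-dihydronaphthoquinone
Product: 10 8-[4-(benzyloxy)-3-methoxyphenyl]-6-[4-(benzyloxy)-3-methoxybenzyl]-2-methoxy-7-methylnaphthalene-1,4-dione (O,O'-dibenzyl-larreantin)
Conditions: DDQ (1.2 equiv), 1,4-dioxane, rt to 50 °C
Reagents that add atoms: none
Why: DDQ dehydrogenation (hydride abstraction from C8–H, which is benzylic to the alkoxyaryl group, then loss of C7–H), driven by aromatization of ring B; both stereocentres vanish, and any 9 that has already isomerized and oxidized on MnO2 is 10.

Step 6
Reactants: 10 O,O'-dibenzyl-larreantin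
Product: 12 larreantin, via hydroquinone 11 (not isolated)
Conditions: H2 (1 atm), 10% Pd/C, EtOAc/MeOH, rt; filter; then air, rt
Reagents that add atoms: none
Why: Hydrogenolysis of both aryl benzyl ethers over zerovalent palladium, which also reduces the quinone to the naphthalene-1,4-diol 11; air re-oxidizes only this methoxynaphthohydroquinone, whose potential is far below that of the guaiacols, and the conditions are neutral, so the C2 methoxy group is kept.

## Compound list

1 | eugenol (4-allyl-2-methoxyphenol) | C=CCc1ccc(O)c(OC)c1 | starting material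
2 | O-benzyleugenol (4-allyl-1-(benzyloxy)-2-methoxybenzene) | C=CCc1ccc(OCc2ccccc2)c(OC)c1 | intermediate
3 | α-asarone ((E)-1,2,4-trimethoxy-5-(prop-1-en-1-yl)benzene) | C/C=C/c1cc(OC)c(OC)cc1OC | starting material
4 | 1-{(E)-3-[4-(benzyloxy)-3-methoxyphenyl]prop-1-en-1-yl}-2,4,5-trimethoxybenzene | COc1cc(OC)c(OC)cc1/C=C/Cc1ccc(OCc2ccccc2)c(OC)c1 | intermediate
5 | 2-{(E)-3-[4-(benzyloxy)-3-methoxyphenyl]prop-1-en-1-yl}-5-methoxy-1,4-benzoquinone | COC1=CC(=O)C(/C=C/Cc2ccc(OCc3ccccc3)c(OC)c2)=CC1=O | intermediate
6 | O-benzylisoeugenol ((E)-1-(benzyloxy)-2-methoxy-4-(prop-1-en-1-yl)benzene) | C/C=C/c1ccc(OCc2ccccc2)c(OC)c1 | starting material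
7 | cycloadduct (isoquinone methide): 8-[4-(benzyloxy)-3-methoxyphenyl]-6-[4-(benzyloxy)-3-methoxybenzyl]-2-methoxy-7-methyl-6,7,8,8a-tetrahydronaphthalene-1,4-dione; racemic, C7/C8 trans, C6 and C8a a mixture (not isolated) | COC1=CC(=O)C2=CC(Cc3ccc(OCc4ccccc4)c(OC)c3)[C@H](C)[C@@H](c3ccc(OCc4ccccc4)c(OC)c3)C2C1=O | intermediate
8 | trans-8-[4-(benzyloxy)-3-methoxyphenyl]-6-[4-(benzyloxy)-3-methoxybenzyl]-2-methoxy-7-methyl-7,8-dihydronaphthalene-1,4-diol, racemic (not isolated) | COc1cc(O)c2C=C(Cc3ccc(OCc4ccccc4)c(OC)c3)[C@H](C)[C@@H](c3ccc(OCc4ccccc4)c(OC)c3)c2c1O | intermediate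
9 | trans-8-[4-(benzyloxy)-3-methoxyphenyl]-6-[4-(benzyloxy)-3-methoxybenzyl]-2-methoxy-7-methyl-7,8-dihydronaphthalene-1,4-dione, racemic | COC1=CC(=O)C2=C(C1=O)[C@H](c1ccc(OCc3ccccc3)c(OC)c1)[C@@H](C)C(Cc1ccc(OCc3ccccc3)c(OC)c1)=C2 | intermediate
10 | O,O'-dibenzyl-larreantin | COC1=CC(=O)c2cc(Cc3ccc(OCc4ccccc4)c(OC)c3)c(C)c(-c3ccc(OCc4ccccc4)c(OC)c3)c2C1=O | intermediate
11 | 8-(4-hydroxy-3-methoxyphenyl)-6-(4-hydroxy-3-methoxybenzyl)-2-methoxy-7-methylnaphthalene-1,4-diol (not isolated) | COc1cc(O)c2cc(Cc3ccc(O)c(OC)c3)c(C)c(-c3ccc(O)c(OC)c3)c2c1O | intermediate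
12 | larreantin | COC1=CC(=O)c2cc(Cc3ccc(O)c(OC)c3)c(C)c(-c3ccc(O)c(OC)c3)c2C1=O | target

## Step count and least certain steps

Total steps: 6. Longest linear sequence: 6 (1 → 2 → 4 → 5 → 9 → 10 → 12).

**Step 4 (key step).**
- Most likely failure: cycloaddition of the 1,2-disubstituted styrene is too slow. Self-dimerization of 5 then overtakes, or 5 isomerizes by γ-deprotonation at its doubly activated CH2 and oxa-6π closure of the resulting o-quinone methide to a 2H-chromene. Traces of acid could also divert the pair to stepwise attack at the ring carbon with closure on oxygen.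
- Fallback (sets out from 5, returns at 10): a more nucleophilic 2π partner that aromatizes by elimination instead of dehydrogenation. The propiophenone F1 (1-[4-(benzyloxy)-3-methoxyphenyl]propan-1-one, from purchasable propiovanillone and benzyl bromide) is converted with TMSOTf/Et3N into its (Z)-trimethylsilyl enol ether F2. F2 adds to 5 at rt in CH2Cl2 in the same head-to-tail sense (vinyl quinone Diels–Alder reaction with an enol ether) and tautomerizes to the 8-silyloxy-7,8-dihydronaphthalene-1,4-diol F3. Catalytic TsOH eliminates trimethylsilanol to the naphthalene-1,4-diol F4, and MnO2 oxidizes F4 to 10.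

**Step 3.**
- Most likely failure: the styrene radical cation is attacked at the side chain (water or nitrate adding to the alkene, or oxidation of the doubly activated CH2) instead of being demethylated at the ring, and the benzyloxy-guaiacyl ring is over-oxidized.
- Fallback (sets out from 2, returns at 5): the quinone is brought in at its final oxidation level. Cross-metathesis of 2 with pinacol vinylboronate gives the alkenylboronate F5. Suzuki–Miyaura coupling (Pd(PPh3)4, CsF, THF) with 2-bromo-5-methoxy-1,4-benzoquinone F6 (from 2-methoxyhydroquinone by bromination and oxidation) gives 5.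

**Step 2.**
- Most likely failure: the catalyst is sequestered as a chelated 2-methoxybenzylidene resting state formed from 3, the allyl double bond of 2 migrates, and homodimers accumulate.
- Fallback (sets out from 2, returns at 4): Lemieux–Johnson cleavage (OsO4 cat., NaIO4, 2,6-lutidine) of 2 gives the arylacetaldehyde F7. Wittig olefination with the ylide from (2,4,5-trimethoxybenzyl)triphenylphosphonium bromide F8 and NaN(SiMe3)2 gives 4 as an E/Z mixture, which is equilibrated to E with catalytic iodine.

**Step 6.**
- Most likely failure: over-reduction of the naphthoquinone nucleus or stalled hydrogenolysis, and peroxide-mediated degradation of the free guaiacols during aerial re-oxidation.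
- Fallback (sets out from 10, returns at 12, no new compound, F0): non-reductive acidolysis of the benzyl ethers with pentamethylbenzene in CF3CO2H at rt. The quinone is never reduced, and the benzyl cations are trapped by the scavenger.

## Further compounds

F1 | step 4 | 1-[4-(benzyloxy)-3-methoxyphenyl]propan-1-one | CCC(=O)c1ccc(OCc2ccccc2)c(OC)c1
F2 | step 4 | (Z)-{1-[4-(benzyloxy)-3-methoxyphenyl]prop-1-en-1-yl}oxy(trimethyl)silane | C/C=C(\O[Si](C)(C)C)c1ccc(OCc2ccccc2)c(OC)c1
F3 | step 4 | 8-[4-(benzyloxy)-3-methoxyphenyl]-6-[4-(benzyloxy)-3-methoxybenzyl]-2-methoxy-7-methyl-8-(trimethylsilyloxy)-7,8-dihydronaphthalene-1,4-diol (racemic, methyl and silyloxy cis) | COc1cc(O)c2C=C(Cc3ccc(OCc4ccccc4)c(OC)c3)[C@H](C)[C@@](O[Si](C)(C)C)(c3ccc(OCc4ccccc4)c(OC)c3)c2c1O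
F4 | step 4 | 8-[4-(benzyloxy)-3-methoxyphenyl]-6-[4-(benzyloxy)-3-methoxybenzyl]-2-methoxy-7-methylnaphthalene-1,4-diol | COc1cc(O)c2cc(Cc3ccc(OCc4ccccc4)c(OC)c3)c(C)c(-c3ccc(OCc4ccccc4)c(OC)c3)c2c1O
F5 | step 3 | 2-{(E)-3-[4-(benzyloxy)-3-methoxyphenyl]prop-1-en-1-yl}-4,4,5,5-tetramethyl-1,3,2-dioxaborolane | CC1(C)OB(/C=C/Cc2ccc(OCc3ccccc3)c(OC)c2)OC1(C)C
F6 | step 3 | 2-bromo-5-methoxy-1,4-benzoquinone | COC1=CC(=O)C(Br)=CC1=O
F7 | step 2 | [4-(benzyloxy)-3-methoxyphenyl]acetaldehyde | O=CCc1ccc(OCc2ccccc2)c(OC)c1
F8 | step 2 | (2,4,5-trimethoxybenzyl)triphenylphosphonium bromide | COc1cc(OC)c(OC)cc1C[P+](c1ccccc1)(c1ccccc1)c1ccccc1.[Br-]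
F0 | step 6 | none | none
A1 | alternative 1 | (E)-1-[4-(benzyloxy)-3-methoxyphenyl]-3-[4-(benzyloxy)-3-methoxybenzyl]-2-methylbuta-1,3-diene | C=C(Cc1ccc(OCc2ccccc2)c(OC)c1)/C(C)=C/c1ccc(OCc2ccccc2)c(OC)c1
A2 | alternative 1 | 2-methoxy-1,4-benzoquinone | COC1=CC(=O)C=CC1=O
A3 | alternative 1 | endo Diels–Alder adduct: 8-[4-(benzyloxy)-3-methoxyphenyl]-6-[4-(benzyloxy)-3-methoxybenzyl]-2-methoxy-7-methyl-4a,5,8,8a-tetrahydronaphthalene-1,4-dione (racemic, H-4a, H-8 and H-8a cis) | COC1=CC(=O)[C@H]2CC(Cc3ccc(OCc4ccccc4)c(OC)c3)=C(C)[C@@H](c3ccc(OCc4ccccc4)c(OC)c3)[C@H]2C1=O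
A4 | alternative 2 | 1-bromo-2-[4-(benzyloxy)-3-methoxyphenyl]-3-methyl-4-[4-(benzyloxy)-3-methoxybenzyl]benzene | Brc1ccc(Cc2ccc(OCc3ccccc3)c(OC)c2)c(C)c1-c1ccc(OCc2ccccc2)c(OC)c1
A5 | alternative 2 | 3-methoxycyclobut-3-ene-1,2-dione | COC1=CC(=O)C1=O
A6 | alternative 2 | 4-aryl-4-hydroxy-3-methoxycyclobut-2-en-1-one (aryl = 2-[4-(benzyloxy)-3-methoxyphenyl]-3-methyl-4-[4-(benzyloxy)-3-methoxybenzyl]phenyl; racemic) | COC1=CC(=O)C1(O)c1ccc(Cc2ccc(OCc3ccccc3)c(OC)c2)c(C)c1-c1ccc(OCc2ccccc2)c(OC)c1
A7 | alternative 3 | trans-1-[4-(benzyloxy)-3-methoxyphenyl]-3-[4-(benzyloxy)-3-methoxybenzyl]-5,7,8-trimethoxy-2-methyl-1,2-dihydronaphthalene (racemic) | COc1cc(OC)c2C=C(Cc3ccc(OCc4ccccc4)c(OC)c3)[C@H](C)[C@@H](c3ccc(OCc4ccccc4)c(OC)c3)c2c1OC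
A8 | alternative 3 | 1-[4-(benzyloxy)-3-methoxyphenyl]-3-[4-(benzyloxy)-3-methoxybenzyl]-5,7,8-trimethoxy-2-methylnaphthalene | COc1cc(OC)c2cc(Cc3ccc(OCc4ccccc4)c(OC)c3)c(C)c(-c3ccc(OCc4ccccc4)c(OC)c3)c2c1OC
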